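(Readings and results are simulated for an exercise; the scatter is artificial.)

The pitfall in a flask that stops short is to blame the clock, yet birch is down to 3% of its starting material by 25.0 s and its product then stays level within scatter, so the missing share went elsewhere and the question is what each run paid.

| setting | cedar | birch | elm | Tuesday's | Monday's |
|---|---|---|---|---|---|
| starting material | 0.16 mM | 0.46 mM | 0.20 mM | 0.20 mM | 0.60 mM |
| protic impurity | 0.20 mM | 0.20 mM | 0.20 mM | 0.200 mM | 0.200 mM |
| free catalyst | 0.92 µM | 0.92 µM | 2.1 µM | 0.92 µM | 3.0 µM |
| remark | run made earlier | run made earlier | run made earlier |  |  |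
| time |  |  |  | 2.0 min | 1.0 min |

| run | time / s | product / % | starting material / % |
|---|---|---|---|
| cedar | 12.0 | 82 | 4 |
| cedar | 25.0 | 80 | 0 |
| cedar | 40.0 | 83 | 1 |
| cedar | 50.0 | 86 | 0 |
| cedar | 60.0 | 81 | 1 |
| cedar | 80.0 | 85 | 2 |
| birch | 12.0 | 43 | 36 |
| birch | 25.0 | 74 | 3 |
| birch | 40.0 | 76 | 0 |
| birch | 50.0 | 80 | 1 |
| birch | 60.0 | 73 | 0 |
| birch | 80.0 | 75 | 0 |
| elm | 10.0 | 91 | 1 |
| elm | 12.0 | 89 | 0 |
| elm | 25.0 | 90 | 0 |
| elm | 40.0 | 91 | 0 |
| elm | 80.0 | 88 | 1 |

(readings scatter by 2 percentage points)

- which one finishes higher in amount of product, in percent of the starting material charged ("neither" within 2 percentage points) (Tuesday's / Monday's / neither)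
- amount of product at the end, in percent of the starting material charged, Tuesday's
- amount of product at the end, in percent of the starting material charged, Monday's



What do you count first? The turnovers asked of each catalyst, N = c(starting material)/c(free catalyst), which is 217 for Tuesday's and 200 for Monday's, both fewer than birch's 500, and since Tuesday's has 2.0 min and Monday's 1.0 min, each longer than birch's 25.0 s, I set time aside.

And the price of a turnover? I assume that each lost starting material takes one protic impurity, so a plateau gives the fall of c(protic impurity), and I define the toll as the natural logarithm of charged over final c(protic impurity), divided by N. Cedar's plateau readings average 83.0%, which gives 8.41 × 10⁻⁴, birch's average 76.0%, which gives 0.00161, and a straight line in c(starting material) through these two values gives the toll per turnover at Tuesday's charge, 9.43 × 10⁻⁴.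

Your figures? Tuesday's 81.5%; Monday's, at a toll of 0.00196, 89.2%.

Where is that weakest? Monday's charge of starting material lies beyond birch's and its free catalyst above the 0.92 µM of both runs behind the line, so its toll is extrapolated; elm, left out of the line, reckons to 91.4% and its readings average 89.8%, which tests the line at a charge of starting material inside its range, with more free catalyst than cedar or birch.

The forecast gave 82% for Tuesday's and 86% for Monday's, with Monday's higher, holding that “the impurity is consumed stoichiometrically”; its Monday's figure is lower than mine.

The flask gives 81.4% for Tuesday's and 87.2% for Monday's, so Monday's finishes higher.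

    catalyst intermediate → spent catalyst (k = 0.0194 s⁻¹)
    catalyst intermediate → free catalyst + product (k = 24.5 s⁻¹)
    free catalyst ⇌ dormant form (K = 10.0, k = 0.0149 s⁻¹)
    starting material + protic impurity → quenched substrate (k = 200 L mol⁻¹ s⁻¹)
    starting material + free catalyst ⇌ catalyst intermediate (K = 3.89 × 10⁵ L mol⁻¹, k = 7.10 × 10⁵ L mol⁻¹ s⁻¹)

Tuesday's impurity ended at 81% of its charge, a toll of 9.41 × 10⁻⁴ against the 9.43 × 10⁻⁴ reckoned. The neighbour of Tuesday's, charged with 0.0016 mM of free catalyst, is asked 125 turnovers, fewer than Tuesday's, and the same toll reckons its product at 88.9%. That neighbour flask gives 88.2%, with starting material, its limiting reagent, at 0% and protic impurity at 88% of its charge.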